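Saturday's run, with 0.050 M of starting material and 0.050 M of activator, had lost 0.347 of a power of ten of starting material at 90.0 s. So here is the decision for the next flask: keep that starting material, charge twice the activator, and see whether 2.5 min takes off one whole power of ten.

| flask | starting material | activator | remark | time |
|---|---|---|---|---|
| Monday's | 0.025 M | 0.10 M (in portions, 4) | run made earlier; portions every 20 s |  |
| Wednesday's | 0.10 M | 0.10 M (in portions, 4) | run made earlier; portions every 20 s |  |
| Saturday's | 0.050 M | 0.050 M (in portions, 4) | run made earlier; portions every 20 s |  |
| flask | 0.050 M | 0.100 M (in portions, 4) | the portions of activator follow each other after 20 s, the first at the start | 2.5 min |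

| run | time / s | starting material / % | ring / % |
|---|---|---|---|
| Monday's | 10.0 | 90 | 0 |
| Monday's | 12.0 | 89 | 4 |
| Monday's | 15.0 | 89 | 0 |
| Monday's | 25.0 | 80 | 0 |
| Monday's | 40.0 | 65 | 2 |
| Monday's | 60.0 | 48 | 1 |
| Monday's | 90.0 | 22 | 6 |
| Wednesday's | 10.0 | 94 | 1 |
| Wednesday's | 15.0 | 86 | 0 |
| Wednesday's | 25.0 | 77 | 3 |
| Wednesday's | 40.0 | 63 | 0 |
| Wednesday's | 50.0 | 53 | 0 |
| Wednesday's | 80.0 | 29 | 5 |
| Wednesday's | 90.0 | 26 | 6 |
| Saturday's | 10.0 | 96 | 2 |
| Saturday's | 15.0 | 91 | 0 |
| Saturday's | 25.0 | 85 | 0 |
| Saturday's | 50.0 | 70 | 3 |
| Saturday's | 90.0 | 45 | 5 |

(readings scatter by 2 percentage points)

- percent here means starting material units held: one open dimer counts as two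
- what was read earlier has a scatter of 2 percentage points, one standard deviation
- what may be going on: ring <-> isomer of the product; starting material + activated form -> open dimer; activated form -> ring; starting material + activator -> activated form; starting material <-> dormant form
- the reaction counts as stopped when no species that holds the starting material changes by six tenths of a point or more over the second half of the time
- what has gone from starting material into another species counts as reacted, even if it can come back

1. why nothing more happens at 2.5 min, or that something still does (the activator has run out first / it is still moving / forward and back rates have come level / all of the starting material has reacted)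
2. conversion of starting material at 2.5 min
3. amount of ring at 2.5 min, in percent of the starting material charged
4. amount of open dimer at 2.5 min, in percent of the starting material charged

Work in powers of ten. Call the dose the area under [activator] against time, counting every portion as unused from its addition. After the last portion, that is the whole charge times the time less the mean delay of the portions, 30.0 s. If starting material is lost pseudo-first-order, with a rate constant proportional to [activator], equal doses take off equal powers of ten. Read at 90.0 s, one power of ten cost 9.12 M·s on Monday, 10.3 M·s on Wednesday and 8.65 M·s on Saturday, each a reading with its scatter. Their mean, 9.34 M·s, is the decade dose, the dose of activator that took off one power of ten of starting material in these runs.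

The new flask receives 12.0 M·s by 2.5 min, which is 1.28 powers of ten, so I expect 5.20 % left and 94.8 % conversion. One power of ten needs 123 s, less than 2.5 min, so I charge this recipe and keep the time. At 1.25 min I reckon 33.0 % left, so starting material falls by 28 percentage points over the second half of the time, and by the stopping rule above I call the flask still moving at 2.5 min. The dose gives no split between ring and open dimer.

The forecast answers "it is still moving", with 95 % conversion, 13 % ring and 18 % open dimer, adding “Dimer is poorly defined”.

The flask gives "it is still moving", conversion 91.9 %, ring 11.1 % and open dimer 31.4 %.

    ring ⇌ isomer of the product (K = 2.00, k = 0.0770 s⁻¹)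
    starting material + activated form → open dimer (k = 0.420 M⁻¹ s⁻¹)
    activated form → ring (k = 0.0130 s⁻¹)
    starting material + activator → activated form (k = 0.190 M⁻¹ s⁻¹)
    starting material ⇌ dormant form (K = 1.60, k = 0.00300 s⁻¹)

Starting material in the flask stands at 33.3 % at 1.25 min and 8.09 % at 2.50 min, which is 1.09 powers of ten, more than the one asked. Now take the neighbour with 0.17 M of activator, all else held. Its dose is 20.4 M·s, and at the decade dose that makes 2.18 powers of ten, or 0.654 % left. The neighbour holds 2.04 % of starting material, a conversion of 98.0 %. Its open dimer stands at 30.2 %, against 31.4 % in the flask.

(The readings are calculated for substances that don't exist; scatter was added.)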